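The butenolide (O1, C2, C3, C4, C5) is cut at C4–aryl, C3–C2 and C2–O1, which leads back to a C5 tertiary alkynyl carbinol, the ring B aryl Grignard reagent and CO2. The step exploits the tetrasubstituted C3=C4 bond, on which the ring B aryl and the C3 oxygen are cis and C5 and C2 are cis: a C5 magnesium alkoxide directs anti addition of aryl (to C4) and magnesium (to C3) across a C5-bound alkoxyalkyne, and carboxylation plus lactonisation close the ring in the same flask. The precursor is the dry lithium salt of the (S) 2-benzyl-2-hydroxy-4-(silylethoxy)but-3-ynoic acid, with C5 already set.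

Key step: step 12

Remarks on the chemistry (assumptions):
- The target SMILES defines C5 as (S) (O1 > CO2Me > C4 > CH2Ar); all descriptors below follow from it.
- Ring B is built from 3,5-dibromosalicylaldehyde and not from 4-bromocatechol. Metalation of a 4-bromocatechol bis-MOM ether would occur between bromine and oxygen and would place the prenyl group on the wrong carbon.
- An alkoxyalkyne is electron-rich at the carbon β to oxygen (here C4) and electrophilic at the oxygen-bearing carbon (C3). Its own polarisation therefore does not assist aryl delivery to C4, and the C5 alkoxide chelate has to enforce it. For this reason the C5 oxygen is magnesiated before copper or aryl Grignard reagent is admitted.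
- The precursor is kept as a salt throughout, because a free carboxylic acid adds to an alkoxyalkyne.

Step 1
Reactants: 1 4-bromo-2-iodophenol
Product: 2 4-bromo-2-iodo-1-(methoxymethoxy)benzene
Conditions: MOMCl, i-Pr2NEt, CH2Cl2, 0 °C → rt
Reagents that add atoms: chloromethyl methyl ether, COCCl
Why: Williamson-type O-alkylation of the phenol by the α-chloro ether under amine base gives the aryl MOM ether, which later assists ortho magnesiation.

Step 2
Reactants: 2 4-bromo-2-iodo-1-(methoxymethoxy)benzene
Product: 4 4-bromo-1-(methoxymethoxy)-2-(3-methylbut-2-en-1-yl)benzene, via arylmagnesium chloride 3 (not isolated)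
Conditions: i-PrMgCl·LiCl, THF, −30 °C; then CuI (5 mol%), prenyl bromide, −30 → 0 °C
Reagents that add atoms: 1-bromo-3-methylbut-2-ene, CC(C)=CCBr
Why: Halogen–magnesium exchange is far faster at the C–I bond next to the coordinating OMOM group than at C–Br, and the copper-catalysed allylic substitution takes place at the primary carbon of prenyl bromide because attack at the other terminus would create a quaternary benzylic carbon.

Step 3
Reactants: 4 4-bromo-1-(methoxymethoxy)-2-(3-methylbut-2-en-1-yl)benzene; 5 methyl oxirane-2-carboxylate (racemic methyl glycidate)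
Product: 7 methyl 2-hydroxy-3-[4-(methoxymethoxy)-3-(3-methylbut-2-en-1-yl)phenyl]propanoate (racemic), via arylmagnesium bromide 6 (not isolated)
Conditions: Mg turnings, THF, 40 °C; then CuI (10 mol%), 5, −40 → −20 °C
Reagents that add atoms: none
Why: Magnesium insertion gives the aryl Grignard reagent, whose copper-catalysed SN2 opening of the epoxide at its unsubstituted carbon is faster at low temperature than attack on the ester.

Step 4
Reactants: 7 methyl 2-hydroxy-3-[4-(methoxymethoxy)-3-(3-methylbut-2-en-1-yl)phenyl]propanoate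
Product: 8 methyl 3-[4-(methoxymethoxy)-3-(3-methylbut-2-en-1-yl)phenyl]-2-oxopropanoate
Conditions: Dess–Martin periodinane, NaHCO3, CH2Cl2, 0 °C → rt; used at once
Reagents that add atoms: none
Why: Dess–Martin oxidation converts the secondary α-hydroxy ester into the α-keto ester under buffered conditions that spare the aryl MOM ether and the trisubstituted alkene; 8 is used without storage because arylpyruvates enolise and self-condense.

Step 5
Reactants: 9 2-(trimethylsilyl)ethanol; 10 trichloroethylene
Product: 13 [2-(ethynyloxy)ethyl]trimethylsilane, via dichlorovinyl ether 11 (not isolated), via lithium alkoxyacetylide 12 (not isolated)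
Conditions: KH, THF, 0 °C; 10, 0 °C → rt; then n-BuLi (2.4 equiv), −78 → −40 °C; MeOH, −78 °C; used as a titrated toluene solution
Reagents that add atoms: none
Why: The potassium alkoxide of 9 replaces one chlorine of trichloroethylene by elimination–addition, and n-BuLi then removes HCl and exchanges the last chlorine for lithium, so that protonation releases the terminal alkoxyalkyne (ynol ether synthesis from trichloroethylene); the alkoxide is kept cold to avoid Peterson-type loss of ethene.

Step 6
Reactants: 8 methyl 3-[4-(methoxymethoxy)-3-(3-methylbut-2-en-1-yl)phenyl]-2-oxopropanoate; 13 [2-(ethynyloxy)ethyl]trimethylsilane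
Product: 14 methyl (2S)-2-hydroxy-2-{[4-(methoxymethoxy)-3-(3-methylbut-2-en-1-yl)phenyl]methyl}-4-[2-(trimethylsilyl)ethoxy]but-3-ynoate
Conditions: Zn(OTf)2 (20 mol%), (1S,2S)- or (1R,2R)-3-(tert-butyldimethylsilyloxy)-2-(dimethylamino)-1-(4-nitrophenyl)propan-1-ol (22 mol%), Et3N (30 mol%), 13 (2 equiv), toluene, 25–40 °C, slow addition of 8
Reagents that add atoms: none
Why: Catalytic enantioselective alkynylation of an α-ketoester: the zinc alkoxyacetylide formed with the amine adds to the keto form, which is bound through both carbonyl oxygens inside the chiral zinc amino alkoxide, so that one face is attacked and C5 is set as (S) by the choice of ligand enantiomer (to be fixed in a trial run), while the ammonium triflate buffer lets the enol and keto forms of 8 interconvert.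

Step 7
Reactants: 14 methyl (2S)-2-hydroxy-2-{[4-(methoxymethoxy)-3-(3-methylbut-2-en-1-yl)phenyl]methyl}-4-[2-(trimethylsilyl)ethoxy]but-3-ynoate
Product: 15 lithium (2S)-2-hydroxy-2-{[4-(methoxymethoxy)-3-(3-methylbut-2-en-1-yl)phenyl]methyl}-4-[2-(trimethylsilyl)ethoxy]but-3-ynoate
Conditions: LiOH·H2O (1.0 equiv), THF/H2O, 0 °C → rt; evaporation, toluene azeotrope, high vacuum; no acidification
Reagents that add atoms: lithium hydroxide, [Li+].[OH-]
Why: Saponification of the activated α-hydroxy ester by acyl substitution leaves the base-stable alkoxyalkyne, the MOM ether and the quaternary C5 centre untouched, and the product is isolated only as its dry salt.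

Step 8
Reactants: 16 3,5-dibromo-2-hydroxybenzaldehyde
Product: 18 3,5-dibromobenzene-1,2-diol, via aryl formate 17 (not isolated)
Conditions: H2O2 (30% aq.), NaOH (aq.), 0 °C → rt; then HCl (aq.)
Reagents that add atoms: hydrogen peroxide, OO
Why: Dakin oxidation: the hydroperoxide adduct of the ortho-hydroxy aldehyde rearranges with aryl migration to the formate, which is hydrolysed in the same alkaline medium to the catechol.

Step 9
Reactants: 18 3,5-dibromobenzene-1,2-diol
Product: 19 1,5-dibromo-2,3-bis(methoxymethoxy)benzene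
Conditions: MOMCl (2.5 equiv), i-Pr2NEt, CH2Cl2, 0 °C → rt
Reagents that add atoms: chloromethyl methyl ether, COCCl
Why: Double Williamson-type O-alkylation of the catechol gives the bis-acetal, which masks both acidic hydroxyls and activates the neighbouring bromine for exchange.

Step 10
Reactants: 19 1,5-dibromo-2,3-bis(methoxymethoxy)benzene
Product: 21 5-bromo-1,2-bis(methoxymethoxy)-3-(3-methylbut-2-en-1-yl)benzene, via arylmagnesium chloride 20 (not isolated)
Conditions: i-PrMgCl·LiCl (1.05 equiv), THF, 0 °C → rt; then CuI (5 mol%), prenyl bromide, −20 → 0 °C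
Reagents that add atoms: 1-bromo-3-methylbut-2-ene, CC(C)=CCBr
Why: Halogen–magnesium exchange occurs at the bromine ortho to an OMOM group (inductive activation and chelation of magnesium) and not at the bromine flanked by two hydrogens, and copper-catalysed allylic substitution then gives the linear prenyl arene.

Step 11
Reactants: 21 5-bromo-1,2-bis(methoxymethoxy)-3-(3-methylbut-2-en-1-yl)benzene
Product: 22 [3,4-bis(methoxymethoxy)-5-(3-methylbut-2-en-1-yl)phenyl]magnesium bromide
Conditions: Mg turnings, LiCl, THF, 25–40 °C; titrated solution used directly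
Reagents that add atoms: magnesium, [Mg]
Why: Grignard formation by insertion of magnesium into the aryl C–Br bond; the MOM ethers and the trisubstituted alkene are inert.

Step 12
Reactants: 15 lithium (2S)-2-hydroxy-2-{[4-(methoxymethoxy)-3-(3-methylbut-2-en-1-yl)phenyl]methyl}-4-[2-(trimethylsilyl)ethoxy]but-3-ynoate; 22 [3,4-bis(methoxymethoxy)-5-(3-methylbut-2-en-1-yl)phenyl]magnesium bromide; 23 carbon dioxide
Product: 27 (2S)-3-[3,4-bis(methoxymethoxy)-5-(3-methylbut-2-en-1-yl)phenyl]-2-{[4-(methoxymethoxy)-3-(3-methylbut-2-en-1-yl)phenyl]methyl}-5-oxo-4-[2-(trimethylsilyl)ethoxy]-2,5-dihydrofuran-2-carboxylic acid, via magnesium alkoxide 24 (not isolated), via oxamagnesacycle 25 (not isolated), via seco hydroxy diacid 26 (not isolated)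
Conditions: i-PrMgCl (1.0 equiv), THF/toluene, −20 °C; then CuI (5 mol%), 22 (2.0 equiv), −20 → 25 °C; CO2 (dry gas), −20 → 0 °C; HCl (1 M aq.) to pH 2–3, 0 → 25 °C
Reagents that add atoms: none
Why: Proposed new method: deprotonation gives the C5 chloromagnesium alkoxide 24, whose magnesium lies within reach of the alkyne; the aryl group of 22, carried by a catalytic arylcopper–magnesium species, is delivered to C4 from the side opposite to that magnesium while C3 binds it, so that the five-membered oxamagnesacycle 25 (O–C5–C4=C3–Mg) results by anti addition, and its C3–Mg bond then inserts CO2. The closest known reaction type is the copper-catalysed, alkoxide-directed anti-carbomagnesiation of propargylic alcohols followed by CO2 capture to butenolides; new are the oxygen substituent on the alkyne and the carboxylate beside the directing alkoxide. On acidification the seco acid 26, in which the C5 hydroxyl and the new carboxyl are cis on C3=C4, closes the lactone by 5-exo-trig acyl substitution; no stereocentre is formed and the (S) centre at C5 is untouched because none of its bonds is broken. The step needs aryl on C4 with aryl and carboxyl anti, and both follow from ring size: magnesium on C3 completes a five-membered chelate with the C5 oxygen (and a six-membered one with the C5 carboxylate), whereas the reverse orientation would need a four-membered ring. The polarisation of the alkoxyalkyne opposes this (C4 is its electron-rich carbon, C3 its electrophilic one), which is why the alkoxide is magnesiated before copper is admitted, the copper loading is low and an aryl reagent, slow in undirected carbocupration, is used; the C3–Mg bond is in turn stabilised inductively by the geminal oxygen. The C5 carboxyl is masked as its salt against the Grignard reagent.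

Step 13
Reactants: 27 (2S)-3-[3,4-bis(methoxymethoxy)-5-(3-methylbut-2-en-1-yl)phenyl]-2-{[4-(methoxymethoxy)-3-(3-methylbut-2-en-1-yl)phenyl]methyl}-5-oxo-4-[2-(trimethylsilyl)ethoxy]-2,5-dihydrofuran-2-carboxylic acid
Product: 28 methyl (2S)-3-[3,4-bis(methoxymethoxy)-5-(3-methylbut-2-en-1-yl)phenyl]-2-{[4-(methoxymethoxy)-3-(3-methylbut-2-en-1-yl)phenyl]methyl}-5-oxo-4-[2-(trimethylsilyl)ethoxy]-2,5-dihydrofuran-2-carboxylate
Conditions: Me3SiCHN2 (2 M in hexanes), toluene/MeOH 4:1, 0 °C
Reagents that add atoms: (trimethylsilyl)diazomethane, C[Si](C)(C)C=[N+]=[N-]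
Why: O-Methylation of the carboxylic acid by diazomethane released in the flask touches only the acid, since the enol is masked as its silylethyl ether and the phenols as MOM ethers.

Step 14
Reactants: 28 methyl (2S)-3-[3,4-bis(methoxymethoxy)-5-(3-methylbut-2-en-1-yl)phenyl]-2-{[4-(methoxymethoxy)-3-(3-methylbut-2-en-1-yl)phenyl]methyl}-5-oxo-4-[2-(trimethylsilyl)ethoxy]-2,5-dihydrofuran-2-carboxylate
Product: 29 methyl (2S)-3-[3,4-bis(methoxymethoxy)-5-(3-methylbut-2-en-1-yl)phenyl]-4-hydroxy-2-{[4-(methoxymethoxy)-3-(3-methylbut-2-en-1-yl)phenyl]methyl}-5-oxo-2,5-dihydrofuran-2-carboxylate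
Conditions: Bu4NF (1 M in THF, 1.5 equiv), THF, 0 → 25 °C; work-up with cold HCl (0.5 M aq.)
Reagents that add atoms: none
Why: Fluoride attacks silicon and the β-silyl fragmentation (Peterson-type 1,2-elimination) expels ethene and the enolate of the acidic 3-hydroxybutenolide, a good leaving group, while the MOM ethers, the methyl ester and the lactone are stable to fluoride at this temperature.

Step 15
Reactants: 29 methyl (2S)-3-[3,4-bis(methoxymethoxy)-5-(3-methylbut-2-en-1-yl)phenyl]-4-hydroxy-2-{[4-(methoxymethoxy)-3-(3-methylbut-2-en-1-yl)phenyl]methyl}-5-oxo-2,5-dihydrofuran-2-carboxylate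
Product: 30 methyl (2S)-3-[3,4-dihydroxy-5-(3-methylbut-2-en-1-yl)phenyl]-4-hydroxy-2-{[4-hydroxy-3-(3-methylbut-2-en-1-yl)phenyl]methyl}-5-oxo-2,5-dihydrofuran-2-carboxylate (CNP0460191.1)
Conditions: HCl (3 M aq., catalytic), MeOH, 25–40 °C, short reaction time
Reagents that add atoms: none
Why: Acid-catalysed acetal exchange with methanol cleaves the three aryl MOM ethers through oxocarbenium ions under conditions mild enough to spare the prenyl groups, the methyl ester and the enol lactone; C5 is quaternary and cannot epimerise.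

Compound list
1 | 4-bromo-2-iodophenol | Oc1ccc(Br)cc1I | starting material
2 | 4-bromo-2-iodo-1-(methoxymethoxy)benzene | COCOc1ccc(Br)cc1I | intermediate
3 | [5-bromo-2-(methoxymethoxy)phenyl]magnesium chloride | COCOc1ccc(Br)cc1[Mg]Cl | intermediate (not isolated)
4 | 4-bromo-1-(methoxymethoxy)-2-(3-methylbut-2-en-1-yl)benzene | COCOc1ccc(Br)cc1CC=C(C)C | intermediate
5 | methyl oxirane-2-carboxylate (racemic) | COC(=O)C1CO1 | starting material
6 | [4-(methoxymethoxy)-3-(3-methylbut-2-en-1-yl)phenyl]magnesium bromide | COCOc1ccc([Mg]Br)cc1CC=C(C)C | intermediate (not isolated)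
7 | methyl 2-hydroxy-3-[4-(methoxymethoxy)-3-(3-methylbut-2-en-1-yl)phenyl]propanoate (racemic) | COC(=O)C(O)Cc1ccc(OCOC)c(CC=C(C)C)c1 | intermediate
8 | methyl 3-[4-(methoxymethoxy)-3-(3-methylbut-2-en-1-yl)phenyl]-2-oxopropanoate | COC(=O)C(=O)Cc1ccc(OCOC)c(CC=C(C)C)c1 | intermediate
9 | 2-(trimethylsilyl)ethanol | OCC[Si](C)(C)C | starting material
10 | trichloroethylene | ClC=C(Cl)Cl | starting material
11 | (E)-[2-(1,2-dichloroethenyloxy)ethyl]trimethylsilane | Cl/C=C(/Cl)OCC[Si](C)(C)C | intermediate (not isolated)
12 | lithium [2-(trimethylsilyl)ethoxy]acetylide | [Li]C#COCC[Si](C)(C)C | intermediate (not isolated)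
13 | [2-(ethynyloxy)ethyl]trimethylsilane | C#COCC[Si](C)(C)C | intermediate
14 | methyl (2S)-2-hydroxy-2-{[4-(methoxymethoxy)-3-(3-methylbut-2-en-1-yl)phenyl]methyl}-4-[2-(trimethylsilyl)ethoxy]but-3-ynoate | COC(=O)[C@@](C#COCC[Si](C)(C)C)(Cc1ccc(OCOC)c(CC=C(C)C)c1)O | intermediate
15 | lithium (2S)-2-hydroxy-2-{[4-(methoxymethoxy)-3-(3-methylbut-2-en-1-yl)phenyl]methyl}-4-[2-(trimethylsilyl)ethoxy]but-3-ynoate | [Li+].[O-]C(=O)[C@@](C#COCC[Si](C)(C)C)(Cc1ccc(OCOC)c(CC=C(C)C)c1)O | intermediate
16 | 3,5-dibromo-2-hydroxybenzaldehyde | O=Cc1cc(Br)cc(Br)c1O | starting material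
17 | 3,5-dibromo-2-hydroxyphenyl formate | O=COc1cc(Br)cc(Br)c1O | intermediate (not isolated)
18 | 3,5-dibromobenzene-1,2-diol | Oc1cc(Br)cc(Br)c1O | intermediate
19 | 1,5-dibromo-2,3-bis(methoxymethoxy)benzene | COCOc1cc(Br)cc(Br)c1OCOC | intermediate
20 | [5-bromo-2,3-bis(methoxymethoxy)phenyl]magnesium chloride | COCOc1cc(Br)cc([Mg]Cl)c1OCOC | intermediate (not isolated)
21 | 5-bromo-1,2-bis(methoxymethoxy)-3-(3-methylbut-2-en-1-yl)benzene | COCOc1cc(Br)cc(CC=C(C)C)c1OCOC | intermediate
22 | [3,4-bis(methoxymethoxy)-5-(3-methylbut-2-en-1-yl)phenyl]magnesium bromide | Br[Mg]c1cc(OCOC)c(OCOC)c(CC=C(C)C)c1 | intermediate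
23 | carbon dioxide | O=C=O | starting material
24 | chloromagnesium C5 alkoxide of 15 (lithium carboxylate) | [Li+].[O-]C(=O)[C@@](C#COCC[Si](C)(C)C)(Cc1ccc(OCOC)c(CC=C(C)C)c1)O[Mg]Cl | intermediate (not isolated)
25 | five-membered oxamagnesacycle, Mg bound to C3 and to the C5 oxygen, ring B aryl on C4 (lithium carboxylate) | [Li+].[O-]C(=O)[C@@]1(Cc2ccc(OCOC)c(CC=C(C)C)c2)O[Mg]C(OCC[Si](C)(C)C)=C1c1cc(OCOC)c(OCOC)c(CC=C(C)C)c1 | intermediate (not isolated)
26 | open-chain (S) hydroxy diacid, C5 and the new carboxyl cis on C3=C4 (E by CIP) | OC(=O)[C@@](/C(c1cc(OCOC)c(OCOC)c(CC=C(C)C)c1)=C(/OCC[Si](C)(C)C)C(=O)O)(Cc1ccc(OCOC)c(CC=C(C)C)c1)O | intermediate (not isolated)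
27 | (2S)-3-[3,4-bis(methoxymethoxy)-5-(3-methylbut-2-en-1-yl)phenyl]-2-{[4-(methoxymethoxy)-3-(3-methylbut-2-en-1-yl)phenyl]methyl}-5-oxo-4-[2-(trimethylsilyl)ethoxy]-2,5-dihydrofuran-2-carboxylic acid | OC(=O)[C@@]1(Cc2ccc(OCOC)c(CC=C(C)C)c2)OC(=O)C(OCC[Si](C)(C)C)=C1c1cc(OCOC)c(OCOC)c(CC=C(C)C)c1 | intermediate
28 | methyl ester of 27 | COC(=O)[C@@]1(Cc2ccc(OCOC)c(CC=C(C)C)c2)OC(=O)C(OCC[Si](C)(C)C)=C1c1cc(OCOC)c(OCOC)c(CC=C(C)C)c1 | intermediate
29 | methyl (2S)-3-[3,4-bis(methoxymethoxy)-5-(3-methylbut-2-en-1-yl)phenyl]-4-hydroxy-2-{[4-(methoxymethoxy)-3-(3-methylbut-2-en-1-yl)phenyl]methyl}-5-oxo-2,5-dihydrofuran-2-carboxylate | COC(=O)[C@@]1(Cc2ccc(OCOC)c(CC=C(C)C)c2)OC(=O)C(O)=C1c1cc(OCOC)c(OCOC)c(CC=C(C)C)c1 | intermediate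
30 | methyl (2S)-3-[3,4-dihydroxy-5-(3-methylbut-2-en-1-yl)phenyl]-4-hydroxy-2-{[4-hydroxy-3-(3-methylbut-2-en-1-yl)phenyl]methyl}-5-oxo-2,5-dihydrofuran-2-carboxylate | COC(=O)[C@@]1(Cc2ccc(O)c(CC=C(C)C)c2)OC(=O)C(O)=C1c1cc(O)c(O)c(CC=C(C)C)c1 | target

Total step count: 15. Longest linear sequence: 10 steps (1, 2, 3, 4, 6, 7, 12, 13, 14, 15).

Steps most likely to fail

Step 12 (Proposed new method). Under copper control the aryl group may instead add to C3, the electrophilic carbon of the alkoxyalkyne, after which the silylethoxide can be lost to leave an arylalkyne. The hindered, doubly anionic substrate may also fail to add, or the vinylmagnesium may be protonated before CO2 is taken up. The fallback gives up the alkyne and builds the ring by the known crossed aldol addition–lactonisation of two arylpyruvates. It sets out from 22 and 8. Reagent 22 opens 5 under CuI catalysis (THF, −40 °C) to methyl 3-[3,4-bis(methoxymethoxy)-5-(3-methylbut-2-en-1-yl)phenyl]-2-hydroxypropanoate F1, and Dess–Martin oxidation gives methyl 3-[3,4-bis(methoxymethoxy)-5-(3-methylbut-2-en-1-yl)phenyl]-2-oxopropanoate F2. With DBU in DMF the enolate of F2 adds through its benzylic carbon to the ketone of 8, and the new tertiary alkoxide closes onto the ester of F2. This should give, beside the two homodimers and the reversed cross product, the racemate of 29 F3. After chromatographic separation, F3 is resolved on a chiral stationary phase and the (S) enantiomer is 29, where the route is rejoined before step 15.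

Step 6. Enolisation and self-condensation of the arylpyruvate may outrun alkynyl transfer, facial selectivity may be poor, or the zinc Lewis acid may trigger Meyer–Schuster rearrangement of the hydroxy alkoxyalkyne. The fallback replaces catalysis by a stoichiometric, non-selective addition followed by resolution. It sets out from 13 and 8. Compound 13 is deprotonated with n-BuLi to 12, which is transmetalated with LaCl3·2LiCl in THF at −78 °C; the weakly basic lanthanum acetylide should add to the ketone of 8 faster than it enolises it, giving racemic methyl 2-hydroxy-2-{[4-(methoxymethoxy)-3-(3-methylbut-2-en-1-yl)phenyl]methyl}-4-[2-(trimethylsilyl)ethoxy]but-3-ynoate F4. Preparative chromatography of F4 on a chiral stationary phase delivers the (S) enantiomer, which is 14, and the route continues with step 7.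

Step 15. As the phenols are freed, acid may drive cyclisation of a prenyl group onto its neighbouring hydroxyl (chroman formation), or the cleavage may stop short. The fallback avoids protic acid by switching the protecting group. It sets out from 29. Treatment with Me3SiOTf and 2,2'-bipyridyl in CH2Cl2 at 0 °C transfers the methoxymethyl groups to the pyridine nitrogen and should leave the aryl oxygens (and the enol oxygen) silylated, giving the tetrakis(trimethylsilyl) ether of 30 F5. Hydrolysis of F5 with water at neutral pH then gives 30.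

Further compounds
F1 | step 12 | methyl 3-[3,4-bis(methoxymethoxy)-5-(3-methylbut-2-en-1-yl)phenyl]-2-hydroxypropanoate (racemic) | COC(=O)C(O)Cc1cc(OCOC)c(OCOC)c(CC=C(C)C)c1
F2 | step 12 | methyl 3-[3,4-bis(methoxymethoxy)-5-(3-methylbut-2-en-1-yl)phenyl]-2-oxopropanoate | COC(=O)C(=O)Cc1cc(OCOC)c(OCOC)c(CC=C(C)C)c1
F3 | step 12 | racemate of 29 | COC(=O)C1(Cc2ccc(OCOC)c(CC=C(C)C)c2)OC(=O)C(O)=C1c1cc(OCOC)c(OCOC)c(CC=C(C)C)c1
F4 | step 6 | racemate of 14 | COC(=O)C(C#COCC[Si](C)(C)C)(Cc1ccc(OCOC)c(CC=C(C)C)c1)O
F5 | step 15 | tetrakis(trimethylsilyl) ether of 30 (three phenol oxygens and the C3 enol oxygen silylated) | COC(=O)[C@@]1(Cc2ccc(O[Si](C)(C)C)c(CC=C(C)C)c2)OC(=O)C(O[Si](C)(C)C)=C1c1cc(O[Si](C)(C)C)c(O[Si](C)(C)C)c(CC=C(C)C)c1
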